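Assumption: the SMILES is taken as drawn, i.e. (4S,5R,6R,8R) with a cis-4,5-epoxide. Germacrane locants are used as shorthand: C1 ketone, C4/C5 epoxide (C15 methyl on C4), C6 lactone CH–O, C7=C11 butenolide alkene, C8 ester carbon, C10=C14 exomethylene, C12 lactone C=O, C13 CH2OAc. A step run in one flask through an unisolated intermediate counts as one step.

**Retrosynthetic overview**
1. Ten-membered ring (formed last): C1–C10 bond by intramolecular Ni/Cr addition of the 2-iodoallyl unit to the C1 aldehyde, then oxidation to the α-methylene ketone.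
2. Butenolide (formed second): C6–C7 bond and lactone C–O in one operation, by Ni/Cr addition of the C7–C14 (Z)-β-triflyloxy acrylate to the C1–C6 cis-epoxy aldehyde; Felkin–Anh control sets C6.
3. C1–C6 fragment: (Z)-trisubstituted allylic alcohol by B-alkyl Suzuki coupling; Sharpless epoxidation sets C4/C5 (epoxide formed first).
4. C7–C14 fragment: C8 from methyl (R)-glycidate; tetrasubstituted (Z)-enol triflate from a β-keto ester built by Mukaiyama aldol and oxidation.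
5. Acetate (C13) and methacrylate (C8) go on after the coupling, before the vinylsilane is turned into the vinyl iodide.

**C1–C6 fragment**

Step 1
Reactants: 1 but-2-yn-1-ol
Product: 3 (2Z)-3-iodobut-2-en-1-ol, via cyclic alkenylalanate 2 (not isolated)
Conditions: Red-Al, THF, 0 °C→rt; then I2, THF, −78→0 °C
Reagents that add atoms: iodine, II
Why: Hydroxyl-directed trans-hydroalumination puts aluminium on C3 in a five-membered alanate, and iodinolysis with retention gives the Z iodide (iodine cis to CH2OH).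

Step 2
Reactants: 3 (2Z)-3-iodobut-2-en-1-ol; 4 3,3-dimethoxyprop-1-ene
Product: 6 (2Z)-6,6-dimethoxy-3-methylhex-2-en-1-ol, via B-alkyl-9-BBN 5 (not isolated)
Conditions: 4, 9-BBN-H, THF, 0 °C→rt; then 3, Pd(dppf)Cl2 (5 mol%), AsPh3, Cs2CO3, DMF/H2O, rt
Reagents that add atoms: none
Why: Anti-Markovnikov hydroboration followed by B-alkyl Suzuki–Miyaura coupling proceeds with retention at the alkenyl iodide, so the new chain ends up cis to CH2OH (Z olefin).

Step 3
Reactants: 6 (2Z)-6,6-dimethoxy-3-methylhex-2-en-1-ol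
Product: 7 [(2R,3S)-3-(3,3-dimethoxypropyl)-3-methyloxiran-2-yl]methanol
Conditions: Ti(OiPr)4 (10 mol%), D-(−)-diethyl tartrate (12 mol%), t-BuOOH, 4 Å MS, CH2Cl2, −20 °C
Reagents that add atoms: tert-butyl hydroperoxide, CC(C)(C)OO
Why: Sharpless asymmetric epoxidation with D-(−)-tartrate gives the 2R epoxy alcohol (the nerol-type substrate gives 2S,3R with L-(+)-tartrate), which sets C4 and C5 with the cis geometry inherited from the Z olefin.

Step 4
Reactants: 7 [(2R,3S)-3-(3,3-dimethoxypropyl)-3-methyloxiran-2-yl]methanol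
Product: 8 (2S,3S)-3-(3,3-dimethoxypropyl)-3-methyloxirane-2-carbaldehyde
Conditions: TEMPO (10 mol%), PhI(OAc)2, CH2Cl2, rt; used crude
Reagents that add atoms: none
Why: TEMPO/hypervalent-iodine oxidation of the primary alcohol is near-neutral and leaves the epoxide, the acetal and the α-stereocentre untouched.

**C7–C14 fragment**

Step 5
Reactants: 9 methyl (2R)-oxirane-2-carboxylate; 10 (1-bromoethenyl)trimethylsilane
Product: 13 methyl (2R)-2-[(triethylsilyl)oxy]-4-(trimethylsilyl)pent-4-enoate, via alkenyl Grignard reagent 11 (not isolated), via magnesium alkoxide 12 (not isolated)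
Conditions: Mg, THF, 40 °C; then CuI (10 mol%), 9, THF, −40 °C; then Et3SiCl, imidazole (cat.), DMF, 0 °C→rt
Reagents that add atoms: chlorotriethylsilane, CC[Si](Cl)(CC)CC
Why: Copper-catalysed SN2 opening of the glycidate at its CH2 terminus leaves the stereocentre (C8, R) untouched, and the alkoxide is silylated in the same flask.

Step 6
Reactants: 13 methyl (2R)-2-[(triethylsilyl)oxy]-4-(trimethylsilyl)pent-4-enoate
Product: 14 (2R)-2-[(triethylsilyl)oxy]-4-(trimethylsilyl)pent-4-enal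
Conditions: DIBAL-H (1.1 equiv), CH2Cl2, −78 °C; MeOH, Rochelle salt
Reagents that add atoms: none
Why: DIBAL half-reduction of an α-silyloxy ester stops at the chelated aluminium hemiacetal at −78 °C and releases the aldehyde on work-up without epimerisation.

Step 7
Reactants: 15 methyl 3-hydroxypropanoate
Product: 16 methyl 3-[(triethylsilyl)oxy]propanoate
Conditions: Et3SiCl, imidazole, CH2Cl2, 0 °C→rt
Reagents that add atoms: chlorotriethylsilane, CC[Si](Cl)(CC)CC
Why: Standard silylation of a primary alcohol.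

Step 8
Reactants: 16 methyl 3-[(triethylsilyl)oxy]propanoate
Product: 18 1-methoxy-3-[(triethylsilyl)oxy]-1-[(trimethylsilyl)oxy]prop-1-ene (E/Z mixture), via lithium ester enolate 17 (not isolated)
Conditions: LDA, Me3SiCl (in situ quench), THF, −78 °C; non-aqueous work-up
Reagents that add atoms: chlorotrimethylsilane, C[Si](C)(C)Cl
Why: Kinetic enolisation with internal silyl trapping gives the ketene silyl acetal before the β-silyloxy enolate can eliminate.

Step 9
Reactants: 14 (2R)-2-[(triethylsilyl)oxy]-4-(trimethylsilyl)pent-4-enal; 18 1-methoxy-3-[(triethylsilyl)oxy]-1-[(trimethylsilyl)oxy]prop-1-ene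
Product: 19 methyl (4R)-3-hydroxy-4-[(triethylsilyl)oxy]-2-{[(triethylsilyl)oxy]methyl}-6-(trimethylsilyl)hept-6-enoate (C2/C3 epimer mixture)
Conditions: BF3·OEt2 (pre-complexed with 14), CH2Cl2, −78 °C; aq. NaHCO3
Reagents that add atoms: none
Why: Mukaiyama aldol addition under Lewis-acid conditions avoids base at the epimerisable α-silyloxy aldehyde; the two new centres are erased in steps 10–11, so their ratio does not matter.

Step 10
Reactants: 19 methyl (4R)-3-hydroxy-4-[(triethylsilyl)oxy]-2-{[(triethylsilyl)oxy]methyl}-6-(trimethylsilyl)hept-6-enoate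
Product: 20 methyl (4R)-3-oxo-4-[(triethylsilyl)oxy]-2-{[(triethylsilyl)oxy]methyl}-6-(trimethylsilyl)hept-6-enoate
Conditions: Dess–Martin periodinane, CH2Cl2, 0 °C→rt
Reagents that add atoms: none
Why: Dess–Martin oxidation of the secondary alcohol gives the β-keto ester under non-basic conditions that spare the silyl ethers and C8.

Step 11
Reactants: 20 methyl (4R)-3-oxo-4-[(triethylsilyl)oxy]-2-{[(triethylsilyl)oxy]methyl}-6-(trimethylsilyl)hept-6-enoate
Product: 22 methyl (2Z,4R)-4-[(triethylsilyl)oxy]-2-{[(triethylsilyl)oxy]methyl}-3-{[(trifluoromethyl)sulfonyl]oxy}-6-(trimethylsilyl)hepta-2,6-dienoate, via chelated sodium enolate 21 (not isolated)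
Conditions: NaH (1.05 equiv), Et2O, 0 °C; then Tf2O, −78→−20 °C
Reagents that add atoms: trifluoromethanesulfonic anhydride, O=S(=O)(OS(=O)(=O)C(F)(F)F)C(F)(F)F
Why: Enolisation occurs only at the doubly activated C11, and the sodium chelate between enolate oxygen and ester carbonyl fixes the U-shaped geometry, so O-triflation gives the enol triflate with OTf cis to CO2Me (C8 cis to C13).

**Coupling and end game**

Step 12
Reactants: 8 (2S,3S)-3-(3,3-dimethoxypropyl)-3-methyloxirane-2-carbaldehyde; 22 methyl (2Z,4R)-4-[(triethylsilyl)oxy]-2-{[(triethylsilyl)oxy]methyl}-3-{[(trifluoromethyl)sulfonyl]oxy}-6-(trimethylsilyl)hepta-2,6-dienoate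
Product: 24 (5R)-5-[(2R,3S)-3-(3,3-dimethoxypropyl)-3-methyloxiran-2-yl]-4-{(1R)-1-[(triethylsilyl)oxy]-3-(trimethylsilyl)but-3-en-1-yl}-3-{[(triethylsilyl)oxy]methyl}furan-2(5H)-one, via hydroxy ester chromium alkoxide 23 (not isolated)
Conditions: CrCl2 (6 equiv), NiCl2 (2 mol%), DMF, rt, 24 h; aq. work-up
Reagents that add atoms: none
Why: In this Nozaki–Hiyama–Kishi coupling the alkenylchromium adds to the epoxy aldehyde in the Felkin–Anh sense (epoxide C–O anti to the nucleophile, reinforced by the cis substituent) to set C6 as R, and the alkoxide closes on the cis ester to give the butenolide.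

Step 13
Reactants: 24 (5R)-5-[(2R,3S)-3-(3,3-dimethoxypropyl)-3-methyloxiran-2-yl]-4-{(1R)-1-[(triethylsilyl)oxy]-3-(trimethylsilyl)but-3-en-1-yl}-3-{[(triethylsilyl)oxy]methyl}furan-2(5H)-one
Product: 25 (5R)-5-[(2R,3S)-3-(3,3-dimethoxypropyl)-3-methyloxiran-2-yl]-4-[(1R)-1-hydroxy-3-(trimethylsilyl)but-3-en-1-yl]-3-(hydroxymethyl)furan-2(5H)-one
Conditions: PPTS (cat.), MeOH, 0 °C→rt
Reagents that add atoms: none
Why: Mild acid-catalysed methanolysis removes both triethylsilyl ethers while the dimethyl acetal, the vinylsilane and the epoxide survive.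

Step 14
Reactants: 25 (5R)-5-[(2R,3S)-3-(3,3-dimethoxypropyl)-3-methyloxiran-2-yl]-4-[(1R)-1-hydroxy-3-(trimethylsilyl)but-3-en-1-yl]-3-(hydroxymethyl)furan-2(5H)-one
Product: 27 (1R)-1-{(2R)-4-(acetoxymethyl)-2-[(2R,3S)-3-(3,3-dimethoxypropyl)-3-methyloxiran-2-yl]-5-oxo-2,5-dihydrofuran-3-yl}-3-(trimethylsilyl)but-3-en-1-yl 2-methylprop-2-enoate, via primary monoacetate 26 (not isolated)
Conditions: AcCl (1.05 equiv), 2,4,6-collidine, CH2Cl2, −78 °C; then methacryloyl chloride, Et3N, DMAP (cat.), −40→0 °C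
Reagents that add atoms: acetyl chloride, CC(Cl)=O; methacryloyl chloride, C=C(C)C(Cl)=O
Why: Sequential O-acylation: acetyl chloride/collidine at low temperature takes only the unhindered primary allylic alcohol, after which DMAP-catalysed acylation esterifies the remaining secondary C8 alcohol.

Step 15
Reactants: 27 (1R)-1-{(2R)-4-(acetoxymethyl)-2-[(2R,3S)-3-(3,3-dimethoxypropyl)-3-methyloxiran-2-yl]-5-oxo-2,5-dihydrofuran-3-yl}-3-(trimethylsilyl)but-3-en-1-yl 2-methylprop-2-enoate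
Product: 28 (1R)-1-{(2R)-4-(acetoxymethyl)-2-[(2R,3S)-3-(3,3-dimethoxypropyl)-3-methyloxiran-2-yl]-5-oxo-2,5-dihydrofuran-3-yl}-3-iodobut-3-en-1-yl 2-methylprop-2-enoate
Conditions: NIS, MeCN/ClCH2CN 4:1, 0 °C→rt, dark
Reagents that add atoms: N-iodosuccinimide, O=C1CCC(=O)N1I
Why: Electrophilic ipso-iododesilylation converts the vinylsilane into the 2-iodoalkene; the electron-poor butenolide and methacrylate alkenes do not compete and no free hydroxyl is present.

Step 16
Reactants: 28 (1R)-1-{(2R)-4-(acetoxymethyl)-2-[(2R,3S)-3-(3,3-dimethoxypropyl)-3-methyloxiran-2-yl]-5-oxo-2,5-dihydrofuran-3-yl}-3-iodobut-3-en-1-yl 2-methylprop-2-enoate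
Product: 29 (1R)-1-{(2R)-4-(acetoxymethyl)-2-[(2R,3S)-3-methyl-3-(3-oxopropyl)oxiran-2-yl]-5-oxo-2,5-dihydrofuran-3-yl}-3-iodobut-3-en-1-yl 2-methylprop-2-enoate
Conditions: PPTS (cat.), acetone/H2O 9:1, 45 °C
Reagents that add atoms: water, O
Why: Mild acetal hydrolysis frees the C1 aldehyde; with both hydroxyls already acylated there is no internal nucleophile to open the epoxide.

Step 17
Reactants: 29 (1R)-1-{(2R)-4-(acetoxymethyl)-2-[(2R,3S)-3-methyl-3-(3-oxopropyl)oxiran-2-yl]-5-oxo-2,5-dihydrofuran-3-yl}-3-iodobut-3-en-1-yl 2-methylprop-2-enoate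
Product: 30 (4S,5R,6R,8R)-13-acetoxy-4,5-epoxy-1-hydroxygermacra-7(11),10(14)-dien-12,6-olid-8-yl 2-methylprop-2-enoate (C1 epimer mixture)
Conditions: CrCl2 (10 equiv), NiCl2 (5 mol%), DMSO/THF, 2 mM, slow addition, rt
Reagents that add atoms: none
Why: Intramolecular Nozaki–Hiyama–Kishi reaction is aldehyde-selective in the presence of the esters, lactone and epoxide and closes the ten-membered ring at C1–C10; the new C1 carbinol centre is removed in step 18.

Step 18
Reactants: 30 (4S,5R,6R,8R)-13-acetoxy-4,5-epoxy-1-hydroxygermacra-7(11),10(14)-dien-12,6-olid-8-yl 2-methylprop-2-enoate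
Product: 31 (4S,5R,6R,8R)-13-acetoxy-4,5-epoxy-1-oxogermacra-7(11),10(14)-dien-12,6-olid-8-yl 2-methylprop-2-enoate (target)
Conditions: Dess–Martin periodinane, CH2Cl2, 0 °C→rt
Reagents that add atoms: none
Why: Dess–Martin oxidation of the allylic alcohol gives the α-methylene ketone under neutral conditions without touching the four existing stereocentres.

**Compound list**
1 | but-2-yn-1-ol | CC#CCO | starting material
2 | sodium 2,2-bis(2-methoxyethoxy)-3-methyl-2,5-dihydro-1,2-oxaluminol-2-uide (cyclic alkenylalanate) | CC1=CCO[Al-]1(OCCOC)OCCOC.[Na+] | intermediate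
3 | (2Z)-3-iodobut-2-en-1-ol | C/C(I)=C/CO | intermediate
4 | 3,3-dimethoxyprop-1-ene | C=CC(OC)OC | starting material
5 | 9-(3,3-dimethoxypropyl)-9-borabicyclo[3.3.1]nonane | COC(OC)CCB1C2CCCC1CCC2 | intermediate
6 | (2Z)-6,6-dimethoxy-3-methylhex-2-en-1-ol | OC/C=C(/C)CCC(OC)OC | intermediate
7 | [(2R,3S)-3-(3,3-dimethoxypropyl)-3-methyloxiran-2-yl]methanol | COC(OC)CC[C@]1(C)O[C@@H]1CO | intermediate
8 | (2S,3S)-3-(3,3-dimethoxypropyl)-3-methyloxirane-2-carbaldehyde | COC(OC)CC[C@]1(C)O[C@@H]1C=O | intermediate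
9 | methyl (2R)-oxirane-2-carboxylate | COC(=O)[C@H]1CO1 | starting material
10 | (1-bromoethenyl)trimethylsilane | C=C(Br)[Si](C)(C)C | starting material
11 | [1-(trimethylsilyl)ethenyl]magnesium bromide | C=C([Mg]Br)[Si](C)(C)C | intermediate
12 | bromomagnesium alkoxide of methyl (2R)-2-hydroxy-4-(trimethylsilyl)pent-4-enoate | COC(=O)[C@H](O[Mg]Br)CC(=C)[Si](C)(C)C | intermediate
13 | methyl (2R)-2-[(triethylsilyl)oxy]-4-(trimethylsilyl)pent-4-enoate | COC(=O)[C@H](O[Si](CC)(CC)CC)CC(=C)[Si](C)(C)C | intermediate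
14 | (2R)-2-[(triethylsilyl)oxy]-4-(trimethylsilyl)pent-4-enal | O=C[C@H](O[Si](CC)(CC)CC)CC(=C)[Si](C)(C)C | intermediate
15 | methyl 3-hydroxypropanoate | COC(=O)CCO | starting material
16 | methyl 3-[(triethylsilyl)oxy]propanoate | COC(=O)CCO[Si](CC)(CC)CC | intermediate
17 | lithium 1-methoxy-3-[(triethylsilyl)oxy]prop-1-en-1-olate | COC([O-])=CCO[Si](CC)(CC)CC.[Li+] | intermediate
18 | 1-methoxy-3-[(triethylsilyl)oxy]-1-[(trimethylsilyl)oxy]prop-1-ene (E/Z mixture) | COC(O[Si](C)(C)C)=CCO[Si](CC)(CC)CC | intermediate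
19 | methyl (4R)-3-hydroxy-4-[(triethylsilyl)oxy]-2-{[(triethylsilyl)oxy]methyl}-6-(trimethylsilyl)hept-6-enoate (C2/C3 epimers) | COC(=O)C(CO[Si](CC)(CC)CC)C(O)[C@H](O[Si](CC)(CC)CC)CC(=C)[Si](C)(C)C | intermediate
20 | methyl (4R)-3-oxo-4-[(triethylsilyl)oxy]-2-{[(triethylsilyl)oxy]methyl}-6-(trimethylsilyl)hept-6-enoate | COC(=O)C(CO[Si](CC)(CC)CC)C(=O)[C@H](O[Si](CC)(CC)CC)CC(=C)[Si](C)(C)C | intermediate
21 | sodium (Z)-enolate of 20 | COC(=O)/C(CO[Si](CC)(CC)CC)=C(\[O-])[C@H](O[Si](CC)(CC)CC)CC(=C)[Si](C)(C)C.[Na+] | intermediate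
22 | methyl (2Z,4R)-4-[(triethylsilyl)oxy]-2-{[(triethylsilyl)oxy]methyl}-3-{[(trifluoromethyl)sulfonyl]oxy}-6-(trimethylsilyl)hepta-2,6-dienoate | COC(=O)/C(CO[Si](CC)(CC)CC)=C(\OS(=O)(=O)C(F)(F)F)[C@H](O[Si](CC)(CC)CC)CC(=C)[Si](C)(C)C | intermediate
23 | methyl (2E,4R)-3-{(R)-[(2R,3S)-3-(3,3-dimethoxypropyl)-3-methyloxiran-2-yl](hydroxy)methyl}-4-[(triethylsilyl)oxy]-2-{[(triethylsilyl)oxy]methyl}-6-(trimethylsilyl)hepta-2,6-dienoate (formed as its Cr(III) alkoxide) | COC(OC)CC[C@]1(C)O[C@@H]1[C@H](O)/C(=C(/CO[Si](CC)(CC)CC)C(=O)OC)[C@H](O[Si](CC)(CC)CC)CC(=C)[Si](C)(C)C | intermediate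
24 | (5R)-5-[(2R,3S)-3-(3,3-dimethoxypropyl)-3-methyloxiran-2-yl]-4-{(1R)-1-[(triethylsilyl)oxy]-3-(trimethylsilyl)but-3-en-1-yl}-3-{[(triethylsilyl)oxy]methyl}furan-2(5H)-one | COC(OC)CC[C@]1(C)O[C@@H]1[C@@H]1OC(=O)C(CO[Si](CC)(CC)CC)=C1[C@H](O[Si](CC)(CC)CC)CC(=C)[Si](C)(C)C | intermediate
25 | (5R)-5-[(2R,3S)-3-(3,3-dimethoxypropyl)-3-methyloxiran-2-yl]-4-[(1R)-1-hydroxy-3-(trimethylsilyl)but-3-en-1-yl]-3-(hydroxymethyl)furan-2(5H)-one | COC(OC)CC[C@]1(C)O[C@@H]1[C@@H]1OC(=O)C(CO)=C1[C@H](O)CC(=C)[Si](C)(C)C | intermediate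
26 | {(5R)-5-[(2R,3S)-3-(3,3-dimethoxypropyl)-3-methyloxiran-2-yl]-4-[(1R)-1-hydroxy-3-(trimethylsilyl)but-3-en-1-yl]-2-oxo-2,5-dihydrofuran-3-yl}methyl acetate | COC(OC)CC[C@]1(C)O[C@@H]1[C@@H]1OC(=O)C(COC(C)=O)=C1[C@H](O)CC(=C)[Si](C)(C)C | intermediate
27 | (1R)-1-{(2R)-4-(acetoxymethyl)-2-[(2R,3S)-3-(3,3-dimethoxypropyl)-3-methyloxiran-2-yl]-5-oxo-2,5-dihydrofuran-3-yl}-3-(trimethylsilyl)but-3-en-1-yl 2-methylprop-2-enoate | COC(OC)CC[C@]1(C)O[C@@H]1[C@@H]1OC(=O)C(COC(C)=O)=C1[C@H](OC(=O)C(C)=C)CC(=C)[Si](C)(C)C | intermediate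
28 | (1R)-1-{(2R)-4-(acetoxymethyl)-2-[(2R,3S)-3-(3,3-dimethoxypropyl)-3-methyloxiran-2-yl]-5-oxo-2,5-dihydrofuran-3-yl}-3-iodobut-3-en-1-yl 2-methylprop-2-enoate | COC(OC)CC[C@]1(C)O[C@@H]1[C@@H]1OC(=O)C(COC(C)=O)=C1[C@H](OC(=O)C(C)=C)CC(I)=C | intermediate
29 | (1R)-1-{(2R)-4-(acetoxymethyl)-2-[(2R,3S)-3-methyl-3-(3-oxopropyl)oxiran-2-yl]-5-oxo-2,5-dihydrofuran-3-yl}-3-iodobut-3-en-1-yl 2-methylprop-2-enoate | O=CCC[C@]1(C)O[C@@H]1[C@@H]1OC(=O)C(COC(C)=O)=C1[C@H](OC(=O)C(C)=C)CC(I)=C | intermediate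
30 | (4S,5R,6R,8R)-13-acetoxy-4,5-epoxy-1-hydroxygermacra-7(11),10(14)-dien-12,6-olid-8-yl 2-methylprop-2-enoate (C1 epimers) | C=C(C)C(=O)O[C@@H]1CC(=C)C(O)CC[C@]2(C)O[C@@H]2[C@@H]2OC(=O)C(COC(C)=O)=C21 | intermediate
31 | (4S,5R,6R,8R)-13-acetoxy-4,5-epoxy-1-oxogermacra-7(11),10(14)-dien-12,6-olid-8-yl 2-methylprop-2-enoate (CNP0266914.1) | C=C(C)C(=O)O[C@@H]1CC(=C)C(=O)CC[C@]2(C)O[C@@H]2[C@@H]2OC(=O)C(COC(C)=O)=C21 | target

**Step count**
Total: 18 steps. Longest linear sequence: 12 steps (5 → 6 → 9 → 10 → 11 → 12 → 13 → 14 → 15 → 16 → 17 → 18; the branch 7 → 8 → 9 … is equally long), i.e. 12/18.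

**Three steps most likely to fail, with fallbacks**

Step 11 (Z-selective tetrasubstituted enol triflate). The enolate may lose silanolate (E1cB) or give an E/Z mixture. The fallback fixes the geometry with a ring instead of a chelate. It sets out from 20: HF·pyridine removes both triethylsilyl groups to give methyl (4R)-4-hydroxy-2-(hydroxymethyl)-3-oxo-6-(trimethylsilyl)hept-6-enoate F1. Treatment with tBu2Si(OTf)2 and 2,6-lutidine ties the C8 and C13 oxygens into the seven-membered silylene keto ester methyl (7R)-2,2-di-tert-butyl-6-oxo-7-[2-(trimethylsilyl)prop-2-en-1-yl]-1,3,2-dioxasilepane-5-carboxylate F2. Enol triflation (iPr2NEt, Tf2O, −78 °C) can now only give the ring-cis olefin, the cyclic enol triflate methyl (7R)-2,2-di-tert-butyl-7-[2-(trimethylsilyl)prop-2-en-1-yl]-6-{[(trifluoromethyl)sulfonyl]oxy}-4,7-dihydro-1,3,2-dioxasilepine-5-carboxylate F3, with OTf cis to CO2Me. Ni/Cr coupling of F3 with 8 under the step-12 conditions gives the silylene-bridged butenolide F4, and HF·pyridine removes the silylene so the route is rejoined at diol 25.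

Step 12 (intermolecular Ni/Cr coupling of a hindered, tetrasubstituted alkenyl triflate; C6 selectivity). If the triflate is sluggish, isomerises at the alkenyl-metal stage or adds unselectively, the alkenylchromium is replaced by a β-magnesio acrylate. The fallback sets out from 22: Pd(PPh3)4, (Me3Sn)2 and LiCl give the alkenylstannane methyl (2Z,4R)-4-[(triethylsilyl)oxy]-2-{[(triethylsilyl)oxy]methyl}-3-(trimethylstannyl)-6-(trimethylsilyl)hepta-2,6-dienoate F5. Iodine converts it with retention into the β-iodoacrylate methyl (2Z,4R)-3-iodo-4-[(triethylsilyl)oxy]-2-{[(triethylsilyl)oxy]methyl}-6-(trimethylsilyl)hepta-2,6-dienoate F6. Iodine–magnesium exchange with iPrMgCl·LiCl at −78 °C (ester-activated iodide, vinylsilane untouched) and addition to 8 at −78 °C gives, after lactonisation of the magnesium alkoxide, butenolide 24, where the route is rejoined.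

Step 17 (ten-membered ring closure by Ni/Cr addition). If oligomerisation or reduction of the iodide wins, the ring is closed at the ketone oxidation level by an acyl coupling instead of an aldehyde addition. The fallback sets out from 29: Pinnick oxidation (NaClO2, NaH2PO4, 2-methylbut-2-ene) gives the carboxylic acid 3-[(2S,3R)-3-{(2R)-4-(acetoxymethyl)-3-[(1R)-3-iodo-1-(methacryloyloxy)but-3-en-1-yl]-5-oxo-2,5-dihydrofuran-2-yl}-2-methyloxiran-2-yl]propanoic acid F7. 2,2'-Dipyridyl disulfide and PPh3 give its S-pyridin-2-yl thioester F8. An intramolecular nickel-catalysed reductive acyl coupling of the alkenyl iodide with the thioester (NiBr2·dtbbpy, Cp2ZrCl2, Zn, high dilution) forms the C1–C10 bond as the enone directly, arriving at target 31 without step 18.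

**Further compounds**
F1 | step 11 | methyl (4R)-4-hydroxy-2-(hydroxymethyl)-3-oxo-6-(trimethylsilyl)hept-6-enoate | COC(=O)C(CO)C(=O)[C@H](O)CC(=C)[Si](C)(C)C
F2 | step 11 | methyl (7R)-2,2-di-tert-butyl-6-oxo-7-[2-(trimethylsilyl)prop-2-en-1-yl]-1,3,2-dioxasilepane-5-carboxylate | COC(=O)C1CO[Si](C(C)(C)C)(C(C)(C)C)O[C@H](CC(=C)[Si](C)(C)C)C1=O
F3 | step 11 | methyl (7R)-2,2-di-tert-butyl-7-[2-(trimethylsilyl)prop-2-en-1-yl]-6-{[(trifluoromethyl)sulfonyl]oxy}-4,7-dihydro-1,3,2-dioxasilepine-5-carboxylate | COC(=O)C1=C(OS(=O)(=O)C(F)(F)F)[C@@H](CC(=C)[Si](C)(C)C)O[Si](C(C)(C)C)(C(C)(C)C)OC1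
F4 | step 11 | O,O'-(di-tert-butylsilanediyl) derivative of diol 25 (silylene bridging the C8 and C13 oxygens, fused to the butenolide) | COC(OC)CC[C@]1(C)O[C@@H]1[C@@H]1OC(=O)C2=C1[C@@H](CC(=C)[Si](C)(C)C)O[Si](C(C)(C)C)(C(C)(C)C)OC2
F5 | step 12 | methyl (2Z,4R)-4-[(triethylsilyl)oxy]-2-{[(triethylsilyl)oxy]methyl}-3-(trimethylstannyl)-6-(trimethylsilyl)hepta-2,6-dienoate | COC(=O)/C(CO[Si](CC)(CC)CC)=C(\[Sn](C)(C)C)[C@H](O[Si](CC)(CC)CC)CC(=C)[Si](C)(C)C
F6 | step 12 | methyl (2Z,4R)-3-iodo-4-[(triethylsilyl)oxy]-2-{[(triethylsilyl)oxy]methyl}-6-(trimethylsilyl)hepta-2,6-dienoate | COC(=O)/C(CO[Si](CC)(CC)CC)=C(\I)[C@H](O[Si](CC)(CC)CC)CC(=C)[Si](C)(C)C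
F7 | step 17 | 3-[(2S,3R)-3-{(2R)-4-(acetoxymethyl)-3-[(1R)-3-iodo-1-(methacryloyloxy)but-3-en-1-yl]-5-oxo-2,5-dihydrofuran-2-yl}-2-methyloxiran-2-yl]propanoic acid | OC(=O)CC[C@]1(C)O[C@@H]1[C@@H]1OC(=O)C(COC(C)=O)=C1[C@H](OC(=O)C(C)=C)CC(I)=C
F8 | step 17 | S-pyridin-2-yl thioester of F7 | O=C(CC[C@]1(C)O[C@@H]1[C@@H]1OC(=O)C(COC(C)=O)=C1[C@H](OC(=O)C(C)=C)CC(I)=C)Sc1ccccn1
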